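## Structural features

The target is the B-type procyanidin trimer (−)-epicatechin-(4β→6)-(+)-catechin-(4α→6)-(+)-catechin. Each of its three flavan-3-ol units has a phloroglucinol-derived ring A fused to a dihydropyran ring C, with a catechol ring B at C2 and a hydroxyl group at C3. Two aryl–alkyl interflavan bonds join the units, upper C4 to middle C6 and middle C4 to lower C6. Both junctions use C6, the ring A carbon para to O1 and flanked by two oxygenated carbons, which is more hindered and less nucleophilic than C8. The eight stereocentres fall into three blocks: upper C2/C3/C4 (2,3-cis, 3,4-trans, aryl 4β), middle C2/C3/C4 (2,3-trans, 3,4-trans, aryl 4α) and lower C2/C3 (trans). Fragile elements are the fifteen phenolic hydroxyls (the catechols oxidise in base and air), the benzylic C2–O1 bonds (C2 epimerises by ring opening once phenols are free) and the two interflavan bonds, which strong acid cleaves. The upper and lower stereocentres can come from the chiral pool, so the real difficulty is the two C6 junctions, which run against the C8 preference of electrophilic substitution, and the α-aryl group at C4 of the middle unit between two bulky rings. The key step exploits that middle ring C, read as O1–C8a–C4a–C4 plus C2–C3, is the formal adduct of a 1-oxadiene (the ortho-quinone methide of ring A, whose methide carbon C4 already bears lower C6) and an E-configured 2-aryl enol ester, so C3–C4, O1–C2 and all three middle stereocentres can form in one cycloaddition.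

## Logic of the disconnections

23 is traced to 22 by cutting fourteen O–benzyl bonds and two aryl C–Br bonds. Masking every phenol and the two outer 3-hydroxyls as benzyl ethers removes the oxidation and epimerisation problems until the last step. The bromines leave under the same conditions, so they cost no step. The forward step must hydrogenolyse sixteen bonds under non-acidic conditions.

22 is traced to 21 by cutting the acetyl C–O bond on the middle 3-oxygen. The acetate is there only because the dienophile must carry a weakly donating oxygen. The forward step is a transesterification that meets no free phenol.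

21 is traced to 15 and 19 by cutting C3–C4 and O1–C2 of the middle ring C. This removes one ring and three stereocentres at once and splits the trimer into a two-unit carbinol and a small alkene. Both 4→6 junctions already exist in 15, so the cycloaddition cannot choose a wrong ring position. The forward step must put C4 on the acetoxy-bearing carbon, approach endo to the outward methide isomer, and select one face of the methide under catalyst control. 15 differs from a bromine-free carbinol by two spectator bromines, on C8 of the middle ring and C8 of the lower unit. They secure both C6 junctions during its assembly, cap the nucleophilic carbons next to the reacting centre, and vanish in the last step.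

15 is traced to 7 and 13 by cutting the bond between the middle ring and the carbinol carbon. This gives two fragments of similar size and uses one of the two equivalent bromines of 7 as the metalation handle. The forward step must exchange one bromine for lithium beside a phenoxide and add the aryllithium to a hindered aldehyde. The configuration of the carbinol does not matter.

7 is traced to 4 and 6 by cutting the upper C4–middle C6 bond. The C4 cation of the upper unit is a standard electrophile, and in 6 the two carbons ortho to the phenol carry bromine, so only the carbon para to the hydroxyl can react. The forward step must deliver the aryl group anti to the 3-benzyloxy group (4β) and must outrun self-condensation of 4.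

6 is traced to 5 by cutting two C–Br bonds ortho to the phenol. 4 is traced to 3 by cutting the C4–O bond, and 3 to 1 by cutting five O–benzyl bonds. These are functional-group changes on commercial materials. The demands are ortho-selective bromination and clean benzylic oxidation.

13 is traced to 11 by cutting the C6–CHO bond, 11 to 10 by cutting C8–Br, and 10 to 8 by cutting five O–benzyl bonds. Bromination takes C8 first, and with C8 blocked the formyl group can only enter at C6. The lower junction is thus fixed by the order of the two substitutions.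

19 is traced to 18 by cutting the vinyl C–O bond, 18 to 17 by exchanging the ligands on boron, and 17 to 16 by cutting the C=C bond. The alkene geometry is set once in the olefination and then carried with retention, which avoids an E/Z mixture of enol acetates.

## Other disconnections considered

Alternative 1: The cut removes O1–C8a and C4–C4a of the lower unit, so the lower ring C is annulated last onto an aryne on the aryl group at middle C4. In the forward step CsF would release the aryne from silylaryl triflate A2, the sodium alkoxide (NaH) of tosyloxy alcohol A3 would add at C8a, and the aryl anion at C4a would displace the primary tosylate to give pentadecabenzyl trimer A1.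
- In favour: the lower junction is C6 by construction, and the benzyloxy group next to the aryne directs the alkoxide to the remote carbon, as required. No stereocentre is made, and A1 is one hydrogenolysis from the target, against two steps in the chosen plan. On these points the alternative is better.
- Against: A2 already contains the middle unit with its 4α-aryl bond, so the hardest element is moved, not solved. The silyl/triflate pair must be placed on a fully substituted, hindered ring. The aryl anion can be protonated before it alkylates, and the alkoxide of A3 can close on its own tosylate.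
- Comparison: both key steps close one ring with two bonds and are equal there. The chosen step also sets three stereocentres and joins two large fragments, so it is ahead on step economy. The alternative avoids acid and catalyst control and is ahead on mechanistic simplicity.

Alternative 2: The cut removes C4a–C8a, C5–C6 and C8–C8a, so the middle ring A is built by benzannulation. In the forward step, heating siloxycyclobutenone A5 with siloxyalkyne A6 would give, through vinylketene [2+2] addition, ring opening and 6π closure, the hexasubstituted phenol A4.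
- In favour: the substitution pattern of ring A follows from the mechanism, with the single free phenol exactly at O1 and both junctions fixed without any blocking group. The conditions are thermal and neutral. On regiocontrol and acid-freedom the alternative is better, and it forms three bonds against two.
- Against: the step makes no stereocentre and leaves the pyran open. A6 must carry C2–C4 as three contiguous acyclic stereocentres, with C4 propargylic and benzylic and so liable to epimerise. A5 places the upper unit on a strained, enolisable ring.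
- A4 has at C2 the configuration opposite to the target, so the later closure must be an invertive Mitsunobu-type etherification at a benzylic carbon bearing an electron-rich aryl group, where ionisation threatens the stereochemistry. The silyl ethers add protecting-group steps.
- Comparison: more bonds per step, but many more steps before and after, and the stereochemical burden shifts to acyclic control.

Alternative 3: The cut removes C4–C4a of the upper unit. In the forward step BF3·OEt2 would open trans-epoxide A8 at its benzylic carbon and the ortho carbon of the symmetric aryl ether would attack anti to the epoxide oxygen, giving A7 with a free upper 3-hydroxyl.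
- In favour: the attacking ring is symmetric, so there is no regiochemical question. The 3,4-trans relation follows from the epoxide geometry without a catalyst, and A7 is one hydrogenolysis from the target. On stereospecificity and on the number of steps after the key step the alternative is better.
- Against: the step makes one bond and one stereocentre only. A8 must already hold the complete middle–lower dimer, so the 4α→6 problem is left for earlier steps. An epoxide benzylic to a trioxygenated ring is expected to ionise easily, which risks loss of stereospecificity and rearrangement to a ketone. The benzylic aryl ether at C2 is itself acid-labile.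
- Comparison: the ring count per step is equal, but the alternative is linear and late on the largest fragment, so the chosen plan is more convergent.

Key step: step 12

Assumption: one enantiomer of the binaphthyl hydrogen phosphate directs attack to the required face of 20, and that enantiomer is taken; the sense of induction cannot be derived from the remote stereocentres.

## Route

Step 1
Reactants: 1 (−)-epicatechin
Product: 3 3,5,7,3',4'-penta-O-benzyl-(−)-epicatechin, via tetrabenzyl ether 2 (not isolated)
Conditions: BnBr, K2CO3, DMF, 0 °C → rt; then NaH, BnBr, 0 °C → rt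
Reagents that add atoms: benzyl bromide BrCc1ccccc1
Why: Williamson etherification in two stages; carbonate benzylates the four phenols without opening ring C, then NaH makes the secondary alkoxide for the fifth benzylation, and no stereocentre is touched.

Step 2
Reactants: 3 3,5,7,3',4'-penta-O-benzyl-(−)-epicatechin
Product: 4 4β-(2-ethoxyethoxy)-3,5,7,3',4'-penta-O-benzylepicatechin
Conditions: 2,3-dichloro-5,6-dicyano-1,4-benzoquinone (DDQ), EtOCH2CH2OH, CH2Cl2, rt
Reagents that add atoms: 2-ethoxyethanol CCOCCO
Why: Benzylic oxidation by hydride abstraction at C4 gives a cation stabilised by the 5,7-dialkoxy ring, which the alcohol should trap anti to the 3-benzyloxy group; the C4 configuration is lost again on ionisation in step 4.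

Step 3
Reactants: 5 3,5-bis(benzyloxy)phenol
Product: 6 2,6-dibromo-3,5-bis(benzyloxy)phenol
Conditions: N-bromosuccinimide (2 equiv), i-Pr2NH (cat.), CH2Cl2, 0 °C
Reagents that add atoms: N-bromosuccinimide BrN1C(=O)CCC1=O
Why: Amine-catalysed ortho-bromination of a phenol; the N-bromoamine hydrogen-bonded to the hydroxyl delivers bromine to both ortho carbons, each of which is also para to a benzyloxy group, and leaves the carbon para to the hydroxyl free.

Step 4
Reactants: 4 4β-(2-ethoxyethoxy)-3,5,7,3',4'-penta-O-benzylepicatechin; 6 2,6-dibromo-3,5-bis(benzyloxy)phenol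
Product: 7 2,6-dibromo-3,5-bis(benzyloxy)-4-(3,5,7,3',4'-penta-O-benzylepicatechin-4β-yl)phenol
Conditions: Me3SiOTf (0.2 equiv), 6 (4 equiv), CH2Cl2, −78 → −40 °C, slow addition of 4
Reagents that add atoms: none
Why: Friedel–Crafts arylation by the C4 cation (interflavan-type coupling); the only unsubstituted carbon of 6 is para to the hydroxyl, so the later 4→6 junction is fixed, and attack anti to the axial 3-benzyloxy group should give the 4β (3,4-trans) product.

Step 5
Reactants: 8 (+)-catechin
Product: 10 3,5,7,3',4'-penta-O-benzyl-(+)-catechin, via tetrabenzyl ether 9 (not isolated)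
Conditions: BnBr, K2CO3, DMF, 0 °C → rt; then NaH, BnBr, 0 °C → rt
Reagents that add atoms: benzyl bromide BrCc1ccccc1
Why: Williamson etherification as in step 1; the mild first stage protects C2 against base-induced epimerisation and no stereocentre is touched.

Step 6
Reactants: 10 3,5,7,3',4'-penta-O-benzyl-(+)-catechin
Product: 11 8-bromo-3,5,7,3',4'-penta-O-benzylcatechin
Conditions: N-bromosuccinimide (1 equiv), CH2Cl2, −40 → 0 °C
Reagents that add atoms: N-bromosuccinimide BrN1C(=O)CCC1=O
Why: Electrophilic aromatic bromination; C8, flanked by the ring oxygen and one benzyloxy group, is the most reactive carbon of a 5,7-dialkoxyflavan and should react before C6.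

Step 7
Reactants: 11 8-bromo-3,5,7,3',4'-penta-O-benzylcatechin
Product: 13 8-bromo-3,5,7,3',4'-penta-O-benzylcatechin-6-carbaldehyde, via iminium chloride 12 (not isolated)
Conditions: POCl3, DMF, ClCH2CH2Cl, 70 °C; then aq NaOAc
Reagents that add atoms: N,N-dimethylformamide CN(C)C=O; water O
Why: Vilsmeier–Haack formylation; with C8 blocked, the chloroiminium electrophile can only enter at C6 of the trioxygenated ring A (ring B is far less activated), and hydrolysis of the iminium salt gives the aldehyde.

Step 8
Reactants: 7 2,6-dibromo-3,5-bis(benzyloxy)-4-(3,5,7,3',4'-penta-O-benzylepicatechin-4β-yl)phenol; 13 8-bromo-3,5,7,3',4'-penta-O-benzylcatechin-6-carbaldehyde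
Product: 15 [3-bromo-2-hydroxy-4,6-bis(benzyloxy)-5-(3,5,7,3',4'-penta-O-benzylepicatechin-4β-yl)phenyl](8-bromo-3,5,7,3',4'-penta-O-benzylcatechin-6-yl)methanol (both carbinol epimers), via dilithio species 14 (not isolated)
Conditions: 7, n-BuLi (2 equiv), THF, −78 °C; then 13, −78 → −20 °C; aq NH4Cl
Reagents that add atoms: none
Why: Phenol deprotonation and bromine–lithium exchange give the 2-lithiophenoxide (the two bromines are interchanged by rotation about the C4–aryl bond), which adds 1,2 to the aldehyde; the new carbinol centre forms unselectively and is erased in step 12.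

Step 9
Reactants: 16 3,4-bis(benzyloxy)benzaldehyde
Product: 17 (E)-2-{2-[3,4-bis(benzyloxy)phenyl]vinyl}-4,4,5,5-tetramethyl-1,3,2-dioxaborolane
Conditions: CH2(Bpin)2, lithium 2,2,6,6-tetramethylpiperidide, THF, 0 °C; then 16, −78 °C → rt
Reagents that add atoms: bis[(pinacolato)boryl]methane CC1(C)OB(CB2OC(C)(C)C(C)(C)O2)OC1(C)C
Why: Boron–Wittig olefination; the lithiated geminal diboronate adds to the aldehyde and syn-elimination of the boron–oxygen pair should give the E-alkenylboronate.

Step 10
Reactants: 17 (E)-2-{2-[3,4-bis(benzyloxy)phenyl]vinyl}-4,4,5,5-tetramethyl-1,3,2-dioxaborolane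
Product: 18 potassium (E)-{2-[3,4-bis(benzyloxy)phenyl]vinyl}trifluoroborate
Conditions: KHF2, MeOH/H2O, rt
Reagents that add atoms: potassium hydrogen difluoride [K+].[F-].F
Why: Ligand exchange on boron from the pinacol ester to the trifluoroborate; the alkene is not involved and keeps its geometry.

Step 11
Reactants: 18 potassium (E)-{2-[3,4-bis(benzyloxy)phenyl]vinyl}trifluoroborate
Product: 19 (E)-2-[3,4-bis(benzyloxy)phenyl]vinyl acetate
Conditions: AcOH, CuBr (10 mol %), 4-(dimethylamino)pyridine (20 mol %), 4 Å MS, O2, MeCN, 60 °C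
Reagents that add atoms: acetic acid CC(=O)O
Why: Chan–Lam–Evans oxidative C–O coupling of an alkenyltrifluoroborate with a carboxylic acid; transmetalation and reductive elimination at copper proceed with retention of the alkene geometry.

Step 12
Reactants: 15 [3-bromo-2-hydroxy-4,6-bis(benzyloxy)-5-(3,5,7,3',4'-penta-O-benzylepicatechin-4β-yl)phenyl](8-bromo-3,5,7,3',4'-penta-O-benzylcatechin-6-yl)methanol; 19 (E)-2-[3,4-bis(benzyloxy)phenyl]vinyl acetate
Product: 21 3,5,7,3',4'-penta-O-benzylepicatechin-(4β→6)-3-O-acetyl-8-bromo-5,7,3',4'-tetra-O-benzylcatechin-(4α→6)-8-bromo-3,5,7,3',4'-penta-O-benzylcatechin, via ortho-quinone methide 20 (not isolated)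
Conditions: 3,3'-bis(2,4,6-triisopropylphenyl)-1,1'-binaphthyl-2,2'-diyl hydrogen phosphate (10 mol %, enantiomer chosen for the required configuration of 21), 19 (3 equiv), 4 Å MS, toluene, 0 °C → rt
Reagents that add atoms: none
Why: The binaphthyl hydrogen phosphate ionises either epimer of 15 with loss of water to the ortho-quinone methide 20, whose protonated form is a diarylmethyl cation stabilised by both trioxygenated rings and paired with the chiral phosphate. The acetoxy-bearing carbon of 19 attacks the methide carbon (C3–C4) while charge develops at the benzylic carbon under the para-benzyloxy group, and the quinone oxygen closes onto it (O1–C2): an asynchronous inverse-electron-demand hetero-Diels–Alder reaction, whose closest known type is the chiral phosphoric acid-catalysed [4+2] cycloaddition of ortho-quinone methides with styrenes. Ring C of the middle unit closes as a six-membered dihydropyran in the [4+2] mode (in the stepwise limit, capture of the benzylic cation by the phenol oxygen). C2 and C3 are set relative to each other by suprafacial addition to the E-alkene (2,3-trans). C4 is set relative to C3 by endo approach of the styrene aryl group to the methide isomer whose lower-unit aryl group points away from the carbonyl oxygen (3,4-trans, all substituents equatorial). The face of 20 that is attacked, and so the absolute configuration of all three centres, is set by the catalyst, because the upper and lower stereocentres lie too far from C4 to bias it; the wrong-face adduct is a diastereomer and separable. The step needs C4-to-C3 regiochemistry, secured because the 3,4-bis(benzyloxy)phenyl group outweighs the weak acetoxy donor, and chemoselectivity, secured because the only free phenol lies para to the upper unit and C8 of the middle and lower rings is capped with bromine.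

Step 13
Reactants: 21 3,5,7,3',4'-penta-O-benzylepicatechin-(4β→6)-3-O-acetyl-8-bromo-5,7,3',4'-tetra-O-benzylcatechin-(4α→6)-8-bromo-3,5,7,3',4'-penta-O-benzylcatechin
Product: 22 3,5,7,3',4'-penta-O-benzylepicatechin-(4β→6)-8-bromo-5,7,3',4'-tetra-O-benzylcatechin-(4α→6)-8-bromo-3,5,7,3',4'-penta-O-benzylcatechin
Conditions: NaOMe (cat.), MeOH/THF, rt
Reagents that add atoms: none
Why: Zemplén transesterification of the secondary acetate; no phenol is free, so the basic medium cannot open ring C or epimerise C2.

Step 14
Reactants: 22 3,5,7,3',4'-penta-O-benzylepicatechin-(4β→6)-8-bromo-5,7,3',4'-tetra-O-benzylcatechin-(4α→6)-8-bromo-3,5,7,3',4'-penta-O-benzylcatechin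
Product: 23 (−)-epicatechin-(4β→6)-(+)-catechin-(4α→6)-(+)-catechin (CNP0163146.4)
Conditions: H2 (1 atm), Pd(OH)2/C, Et3N (2.2 equiv), THF/MeOH/H2O, rt
Reagents that add atoms: none
Why: Hydrogenolysis of the fourteen benzyl ethers with hydrodebromination of the two aryl bromides over Pd(OH)2/C; Et3N takes up the HBr so the acid-labile interflavan bonds are not exposed to acid, and no stereocentre is involved.

## Compound list

1 | (−)-epicatechin | Oc1cc(O)c2c(c1)O[C@H](c1ccc(O)c(O)c1)[C@H](O)C2 | starting material
2 | 5,7,3',4'-tetra-O-benzyl-(−)-epicatechin (not isolated) | c1(OCc9ccccc9)cc(OCc9ccccc9)c2c(c1)O[C@H](c8ccc(OCc9ccccc9)c(OCc9ccccc9)c8)[C@H](O)C2 | intermediate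
3 | 3,5,7,3',4'-penta-O-benzyl-(−)-epicatechin | c1(OCc9ccccc9)cc(OCc9ccccc9)c2c(c1)O[C@H](c8ccc(OCc9ccccc9)c(OCc9ccccc9)c8)[C@H](OCc9ccccc9)C2 | intermediate
4 | 4β-(2-ethoxyethoxy)-3,5,7,3',4'-penta-O-benzylepicatechin | c1(OCc9ccccc9)cc(OCc9ccccc9)c2c(c1)O[C@H](c8ccc(OCc9ccccc9)c(OCc9ccccc9)c8)[C@H](OCc9ccccc9)[C@H]2OCCOCC | intermediate
5 | 3,5-bis(benzyloxy)phenol | Oc1cc(OCc2ccccc2)cc(OCc2ccccc2)c1 | starting material
6 | 2,6-dibromo-3,5-bis(benzyloxy)phenol | Oc1c(Br)c(OCc2ccccc2)cc(OCc2ccccc2)c1Br | intermediate
7 | 2,6-dibromo-3,5-bis(benzyloxy)-4-(3,5,7,3',4'-penta-O-benzylepicatechin-4β-yl)phenol | c1(OCc9ccccc9)cc(OCc9ccccc9)c2c(c1)O[C@H](c8ccc(OCc9ccccc9)c(OCc9ccccc9)c8)[C@H](OCc9ccccc9)[C@H]2c3c(OCc9ccccc9)c(Br)c(O)c(Br)c3OCc9ccccc9 | intermediate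
8 | (+)-catechin | Oc1cc(O)c2c(c1)O[C@H](c1ccc(O)c(O)c1)[C@@H](O)C2 | starting material
9 | 5,7,3',4'-tetra-O-benzyl-(+)-catechin (not isolated) | c1(OCc9ccccc9)cc(OCc9ccccc9)c2c(c1)O[C@H](c8ccc(OCc9ccccc9)c(OCc9ccccc9)c8)[C@@H](O)C2 | intermediate
10 | 3,5,7,3',4'-penta-O-benzyl-(+)-catechin | c1(OCc9ccccc9)cc(OCc9ccccc9)c2c(c1)O[C@H](c8ccc(OCc9ccccc9)c(OCc9ccccc9)c8)[C@@H](OCc9ccccc9)C2 | intermediate
11 | 8-bromo-3,5,7,3',4'-penta-O-benzylcatechin | c1(OCc9ccccc9)cc(OCc9ccccc9)c2c(c1Br)O[C@H](c8ccc(OCc9ccccc9)c(OCc9ccccc9)c8)[C@@H](OCc9ccccc9)C2 | intermediate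
12 | N,N-dimethyl iminium chloride of 13 (not isolated) | c1(OCc9ccccc9)c(C=[N+](C)C)c(OCc9ccccc9)c2c(c1Br)O[C@H](c8ccc(OCc9ccccc9)c(OCc9ccccc9)c8)[C@@H](OCc9ccccc9)C2.[Cl-] | intermediate
13 | 8-bromo-3,5,7,3',4'-penta-O-benzylcatechin-6-carbaldehyde | c1(OCc9ccccc9)c(C=O)c(OCc9ccccc9)c2c(c1Br)O[C@H](c8ccc(OCc9ccccc9)c(OCc9ccccc9)c8)[C@@H](OCc9ccccc9)C2 | intermediate
14 | lithium 2-lithiophenoxide derived from 7 (not isolated) | c1(OCc9ccccc9)cc(OCc9ccccc9)c2c(c1)O[C@H](c8ccc(OCc9ccccc9)c(OCc9ccccc9)c8)[C@H](OCc9ccccc9)[C@H]2c3c(OCc9ccccc9)c(Br)c(O[Li])c([Li])c3OCc9ccccc9 | intermediate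
15 | [3-bromo-2-hydroxy-4,6-bis(benzyloxy)-5-(3,5,7,3',4'-penta-O-benzylepicatechin-4β-yl)phenyl](8-bromo-3,5,7,3',4'-penta-O-benzylcatechin-6-yl)methanol, carbinol epimers | c1(OCc9ccccc9)cc(OCc9ccccc9)c2c(c1)O[C@H](c8ccc(OCc9ccccc9)c(OCc9ccccc9)c8)[C@H](OCc9ccccc9)[C@H]2c3c(OCc9ccccc9)c(Br)c(O)c(c3OCc9ccccc9)C(O)c5c(OCc9ccccc9)c(Br)c6c(c5OCc9ccccc9)C[C@H](OCc9ccccc9)[C@@H](c8ccc(OCc9ccccc9)c(OCc9ccccc9)c8)O6 | intermediate
16 | 3,4-bis(benzyloxy)benzaldehyde | O=Cc1ccc(OCc2ccccc2)c(OCc2ccccc2)c1 | starting material
17 | (E)-2-{2-[3,4-bis(benzyloxy)phenyl]vinyl}-4,4,5,5-tetramethyl-1,3,2-dioxaborolane | CC1(C)OB(/C=C/c2ccc(OCc3ccccc3)c(OCc3ccccc3)c2)OC1(C)C | intermediate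
18 | potassium (E)-{2-[3,4-bis(benzyloxy)phenyl]vinyl}trifluoroborate | [K+].F[B-](F)(F)/C=C/c1ccc(OCc2ccccc2)c(OCc2ccccc2)c1 | intermediate
19 | (E)-2-[3,4-bis(benzyloxy)phenyl]vinyl acetate | CC(=O)O/C=C/c1ccc(OCc2ccccc2)c(OCc2ccccc2)c1 | intermediate
20 | ortho-quinone methide from 15 (not isolated) | c1(OCc9ccccc9)cc(OCc9ccccc9)c2c(c1)O[C@H](c8ccc(OCc9ccccc9)c(OCc9ccccc9)c8)[C@H](OCc9ccccc9)[C@H]2C3=C(OCc9ccccc9)C(=Cc5c(OCc9ccccc9)c(Br)c6c(c5OCc9ccccc9)C[C@H](OCc9ccccc9)[C@@H](c8ccc(OCc9ccccc9)c(OCc9ccccc9)c8)O6)C(=O)C(Br)=C3OCc9ccccc9 | intermediate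
21 | tetradeca-O-benzyl dibromo trimer, middle 3-O-acetate | c1(OCc9ccccc9)cc(OCc9ccccc9)c2c(c1)O[C@H](c8ccc(OCc9ccccc9)c(OCc9ccccc9)c8)[C@H](OCc9ccccc9)[C@H]2c3c(OCc9ccccc9)c(Br)c4c(c3OCc9ccccc9)[C@@H](c5c(OCc9ccccc9)c(Br)c6c(c5OCc9ccccc9)C[C@H](OCc9ccccc9)[C@@H](c8ccc(OCc9ccccc9)c(OCc9ccccc9)c8)O6)[C@H](OC(C)=O)[C@@H](c8ccc(OCc9ccccc9)c(OCc9ccccc9)c8)O4 | intermediate
22 | tetradeca-O-benzyl dibromo trimer, middle 3-hydroxyl free | c1(OCc9ccccc9)cc(OCc9ccccc9)c2c(c1)O[C@H](c8ccc(OCc9ccccc9)c(OCc9ccccc9)c8)[C@H](OCc9ccccc9)[C@H]2c3c(OCc9ccccc9)c(Br)c4c(c3OCc9ccccc9)[C@@H](c5c(OCc9ccccc9)c(Br)c6c(c5OCc9ccccc9)C[C@H](OCc9ccccc9)[C@@H](c8ccc(OCc9ccccc9)c(OCc9ccccc9)c8)O6)[C@H](O)[C@@H](c8ccc(OCc9ccccc9)c(OCc9ccccc9)c8)O4 | intermediate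
23 | (−)-epicatechin-(4β→6)-(+)-catechin-(4α→6)-(+)-catechin, CNP0163146.4 | Oc1cc(O)c2c(c1)O[C@H](c1ccc(O)c(O)c1)[C@H](O)[C@H]2c1c(O)cc2c(c1O)[C@@H](c1c(O)cc3c(c1O)C[C@H](O)[C@@H](c1ccc(O)c(O)c1)O3)[C@H](O)[C@@H](c1ccc(O)c(O)c1)O2 | target

## Step count and least certain steps

Total step count: 14. Longest linear sequence: 7 steps (1 → 2 → 4 → 8 → 12 → 13 → 14, or equally 5 → 6 → 7 → 8 → 12 → 13 → 14).

**Step 12 (key step).** The methide is strongly stabilised and flanked by four ortho substituents, so capture by 19 may be slow. Water could then return, or the free C8 of the upper unit could attack another methide. Facial selectivity may be poor because the catalyst must work against ortho-bromine and benzyloxy groups, and reaction through the inward methide isomer would erode the 3,4-trans relation. Attack through the acetate-activated carbon would give the wrong regiochemistry.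
Fallback: conventional cationic interflavan coupling, setting out from 11 and 4 and returning at 23.
- 11 with DDQ and 2-ethoxyethanol should give the 8-bromo-4-(2-ethoxyethoxy) ether F1.
- F1 and 11 with Me3SiOTf should give the 4α→6 dimer F2; the bromine of 11 directs attack to C6 and the bromine of F1 prevents self-condensation.
- 4 and F2 with Me3SiOTf should give the pentadecabenzyl dibromo trimer F3, since the only free phloroglucinol carbon of F2 is C6 of its upper ring.
- Hydrogenolysis of F3 over Pd(OH)2/C with Et3N gives 23.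
- The weakness of this detour is that the 4α selectivity rests on the substrate alone.

**Step 4.** The cation from 4 can be captured by C8 of a second molecule of 4 (self-condensation) faster than by the hindered, bromine-deactivated carbon of 6. The ortho-selectivity of step 3, on which 6 depends, is also not assured.
Fallback: setting out from 4 and 5 and returning at 7. Me3SiOTf-mediated arylation of the more nucleophilic 5 in excess, separation of the para-arylated phenol F4 from its ortho isomer, then N-bromosuccinimide (2 equiv) with i-Pr2NH (cat.) should give 7. Phenol-directed bromination is expected to outrun bromination at C8 of the upper unit. This detour bypasses step 3 as well.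

**Step 7.** Electrophilic formylation may stall at a carbon flanked by two benzyloxy groups on a bromine-deactivated ring, and prolonged heating with POCl3 risks loss of a benzyl group.
Fallback: setting out from 11 and returning at 13. N-Iodosuccinimide with CF3CO2H (cat.) should give the 8-bromo-6-iodo compound F5. n-BuLi at −90 °C exchanges iodine faster than bromine, and DMF then gives 13.

**Step 8.** Bromine–lithium exchange beside an anionic phenoxide may be incomplete. The dilithio species can be protonated or can metalate a neighbouring benzylic position. Addition to the di-ortho-substituted aldehyde may be slow. The product ionises on acidic supports and must be handled on base-washed silica.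
Fallback: reversed polarity, setting out from 7 and 11 and returning at 15. 7 with n-BuLi (2 equiv) and DMF, a small electrophile, should give the salicylaldehyde F6. The iodide F5 (made from 11 as under step 7) with n-BuLi gives the 6-lithio species, which is added to F6 after deprotonation of its phenol with NaH.

**Step 11.** Protodeboronation or oxidative homocoupling of the electron-rich alkenyltrifluoroborate may compete with C–O coupling.
Fallback: setting out from 16 and returning at 19. Wittig reaction with MeOCH2PPh3Cl and KOt-Bu should give the enol ether F7. Aqueous HCl in THF should give the arylacetaldehyde F8. Ac2O with KOAc then gives 19 as an E/Z mixture, from which the E isomer is separated by chromatography or crystallisation.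

## Further compounds

F1 | step 12 | 8-bromo-4-(2-ethoxyethoxy)-3,5,7,3',4'-penta-O-benzylcatechin (C4 epimers) | c1(OCc9ccccc9)cc(OCc9ccccc9)c2c(c1Br)O[C@H](c8ccc(OCc9ccccc9)c(OCc9ccccc9)c8)[C@@H](OCc9ccccc9)C2OCCOCC
F2 | step 12 | 8-bromo-3,5,7,3',4'-penta-O-benzylcatechin-(4α→6)-8-bromo-3,5,7,3',4'-penta-O-benzylcatechin | c3c(OCc9ccccc9)c(Br)c4c(c3OCc9ccccc9)[C@@H](c5c(OCc9ccccc9)c(Br)c6c(c5OCc9ccccc9)C[C@H](OCc9ccccc9)[C@@H](c8ccc(OCc9ccccc9)c(OCc9ccccc9)c8)O6)[C@H](OCc9ccccc9)[C@@H](c8ccc(OCc9ccccc9)c(OCc9ccccc9)c8)O4
F3 | step 12 | pentadeca-O-benzyl trimer with bromine on C8 of the middle and lower units | c1(OCc9ccccc9)cc(OCc9ccccc9)c2c(c1)O[C@H](c8ccc(OCc9ccccc9)c(OCc9ccccc9)c8)[C@H](OCc9ccccc9)[C@H]2c3c(OCc9ccccc9)c(Br)c4c(c3OCc9ccccc9)[C@@H](c5c(OCc9ccccc9)c(Br)c6c(c5OCc9ccccc9)C[C@H](OCc9ccccc9)[C@@H](c8ccc(OCc9ccccc9)c(OCc9ccccc9)c8)O6)[C@H](OCc9ccccc9)[C@@H](c8ccc(OCc9ccccc9)c(OCc9ccccc9)c8)O4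
F4 | step 4 | 3,5-bis(benzyloxy)-4-(3,5,7,3',4'-penta-O-benzylepicatechin-4β-yl)phenol | c1(OCc9ccccc9)cc(OCc9ccccc9)c2c(c1)O[C@H](c8ccc(OCc9ccccc9)c(OCc9ccccc9)c8)[C@H](OCc9ccccc9)[C@H]2c3c(OCc9ccccc9)cc(O)cc3OCc9ccccc9
F5 | step 7 | 8-bromo-6-iodo-3,5,7,3',4'-penta-O-benzylcatechin | c1(OCc9ccccc9)c(I)c(OCc9ccccc9)c2c(c1Br)O[C@H](c8ccc(OCc9ccccc9)c(OCc9ccccc9)c8)[C@@H](OCc9ccccc9)C2
F6 | step 8 | 3-bromo-2-hydroxy-4,6-bis(benzyloxy)-5-(3,5,7,3',4'-penta-O-benzylepicatechin-4β-yl)benzaldehyde | c1(OCc9ccccc9)cc(OCc9ccccc9)c2c(c1)O[C@H](c8ccc(OCc9ccccc9)c(OCc9ccccc9)c8)[C@H](OCc9ccccc9)[C@H]2c3c(OCc9ccccc9)c(Br)c(O)c(C=O)c3OCc9ccccc9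
F7 | step 11 | 1,2-bis(benzyloxy)-4-(2-methoxyvinyl)benzene (E/Z mixture) | COC=Cc1ccc(OCc2ccccc2)c(OCc2ccccc2)c1
F8 | step 11 | [3,4-bis(benzyloxy)phenyl]acetaldehyde | O=CCc1ccc(OCc2ccccc2)c(OCc2ccccc2)c1
A1 | alternative 1 | pentadeca-O-benzyl trimer | c1(OCc9ccccc9)cc(OCc9ccccc9)c2c(c1)O[C@H](c8ccc(OCc9ccccc9)c(OCc9ccccc9)c8)[C@H](OCc9ccccc9)[C@H]2c3c(OCc9ccccc9)cc4c(c3OCc9ccccc9)[C@@H](c5c(OCc9ccccc9)cc6c(c5OCc9ccccc9)C[C@H](OCc9ccccc9)[C@@H](c8ccc(OCc9ccccc9)c(OCc9ccccc9)c8)O6)[C@H](OCc9ccccc9)[C@@H](c8ccc(OCc9ccccc9)c(OCc9ccccc9)c8)O4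
A2 | alternative 1 | upper–middle dimer bearing at middle C4 a 2,6-bis(benzyloxy)-4-(trifluoromethylsulfonyloxy)-3-(trimethylsilyl)phenyl group | c1(OCc9ccccc9)cc(OCc9ccccc9)c2c(c1)O[C@H](c8ccc(OCc9ccccc9)c(OCc9ccccc9)c8)[C@H](OCc9ccccc9)[C@H]2c3c(OCc9ccccc9)cc4c(c3OCc9ccccc9)[C@@H](c5c(OCc9ccccc9)cc(OS(=O)(=O)C(F)(F)F)c([Si](C)(C)C)c5OCc9ccccc9)[C@H](OCc9ccccc9)[C@@H](c8ccc(OCc9ccccc9)c(OCc9ccccc9)c8)O4
A3 | alternative 1 | 2-(benzyloxy)-3-[3,4-bis(benzyloxy)phenyl]-3-hydroxypropyl 4-methylbenzenesulfonate, configured as lower C2 and C3 | Cc1ccc(cc1)S(=O)(=O)OC[C@H](OCc2ccccc2)[C@H](O)c2ccc(OCc3ccccc3)c(OCc3ccccc3)c2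
A4 | alternative 2 | middle ring A as 5,7-bis(triisopropylsilyl ether) with free C8a phenol, pyran open | c1(OCc9ccccc9)cc(OCc9ccccc9)c2c(c1)O[C@H](c8ccc(OCc9ccccc9)c(OCc9ccccc9)c8)[C@H](OCc9ccccc9)[C@H]2c3c(O[Si](C(C)C)(C(C)C)C(C)C)cc(O)c(c3O[Si](C(C)C)(C(C)C)C(C)C)[C@@H](c5c(OCc9ccccc9)cc6c(c5OCc9ccccc9)C[C@H](OCc9ccccc9)[C@@H](c8ccc(OCc9ccccc9)c(OCc9ccccc9)c8)O6)[C@H](OCc9ccccc9)[C@@H](O[Si](CC)(CC)CC)c8ccc(OCc9ccccc9)c(OCc9ccccc9)c8
A5 | alternative 2 | 2-(3,5,7,3',4'-penta-O-benzylepicatechin-4β-yl)-3-(triisopropylsilyloxy)cyclobut-2-enone | c1(OCc9ccccc9)cc(OCc9ccccc9)c2c(c1)O[C@H](c8ccc(OCc9ccccc9)c(OCc9ccccc9)c8)[C@H](OCc9ccccc9)[C@H]2C3=C(O[Si](C(C)C)(C(C)C)C(C)C)CC3=O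
A6 | alternative 2 | triisopropylsilyloxyalkyne carrying the middle C4–C2 chain and the lower unit | CC(C)[Si](C(C)C)(C(C)C)OC#C[C@@H](c5c(OCc9ccccc9)cc6c(c5OCc9ccccc9)C[C@H](OCc9ccccc9)[C@@H](c8ccc(OCc9ccccc9)c(OCc9ccccc9)c8)O6)[C@H](OCc9ccccc9)[C@@H](O[Si](CC)(CC)CC)c8ccc(OCc9ccccc9)c(OCc9ccccc9)c8
A7 | alternative 3 | tetradeca-O-benzyl 8-bromo trimer with free upper 3-hydroxyl | c1(OCc9ccccc9)cc(OCc9ccccc9)c2c(c1)O[C@H](c8ccc(OCc9ccccc9)c(OCc9ccccc9)c8)[C@H](O)[C@H]2c3c(OCc9ccccc9)cc4c(c3OCc9ccccc9)[C@@H](c5c(OCc9ccccc9)c(Br)c6c(c5OCc9ccccc9)C[C@H](OCc9ccccc9)[C@@H](c8ccc(OCc9ccccc9)c(OCc9ccccc9)c8)O6)[C@H](OCc9ccccc9)[C@@H](c8ccc(OCc9ccccc9)c(OCc9ccccc9)c8)O4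
A8 | alternative 3 | trans-epoxide of the open upper unit: 3,5-bis(benzyloxy)phenyl ether at C2, epoxide across C3–C4, C4 bonded to C6 of the middle–lower dimer | c1(OCc9ccccc9)cc(OCc9ccccc9)cc(c1)O[C@H](c8ccc(OCc9ccccc9)c(OCc9ccccc9)c8)[C@@H]7O[C@H]7c3c(OCc9ccccc9)cc4c(c3OCc9ccccc9)[C@@H](c5c(OCc9ccccc9)c(Br)c6c(c5OCc9ccccc9)C[C@H](OCc9ccccc9)[C@@H](c8ccc(OCc9ccccc9)c(OCc9ccccc9)c8)O6)[C@H](OCc9ccccc9)[C@@H](c8ccc(OCc9ccccc9)c(OCc9ccccc9)c8)O4
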